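**Retrosynthetic overview**

1. Target 26 ⇐ para-bromination of phenol 25 ⇐ reduction of the lactone carbonyl of tricycle 22 to CH3 (lactol, then tosylhydrazone reduction).
2. 22 ⇐ bromine-atom-transfer 5-exo-dig radical cyclisation of the α-bromo lactone 21. This closes the cyclopentane between the ring CH that carries the secondary methyl group and the ring carbon that carries the bromomethylidene group; it also sets the CH configuration and delivers the (E)-vinyl bromide.
3. Enabling feature: the phenol oxygen is ortho to the quaternary carbon, so O, two aromatic carbons, the quaternary carbon, the future CH(CH3) carbon and the future methyl carbon can form a six-membered aryl lactone when the methyl carbon is raised to a carboxyl. In this temporary ring the future CH(CH3) carbon is the α-carbon (radical site through an α-bromine), and cis ring fusion holds the future methyl cis to the aryl group.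
4. Lactone 19 ⇐ hydroboration, oxidation and lactonisation of enyne 13 ⇐ copper-catalysed enantioselective allylic substitution (aryl–quaternary carbon bond) of phosphate 8 with the arylaluminium from 10; 8 ⇐ syn-carbocupration of ethyl but-2-ynoate.
5. Ring order: aromatic ring (bought), lactone ring (step 8), cyclopentane (step 10), lactone ring opened again (steps 11 and 12).

Key step: step 10

Assumption: the enantiomer of the chiral ligand in step 5 that gives the R quaternary centre is used; the sense of induction has to be assigned in the first run, and the antipodal ligand serves otherwise.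

**Route**

Step 1
Reactants: 1 (4-bromobut-1-yn-1-yl)trimethylsilane; 2 ethyl but-2-ynoate
Product: 6 ethyl (E)-3-methyl-7-(trimethylsilyl)hept-2-en-6-ynoate, via Grignard reagent 3 (not isolated), via alkylcopper 4 (not isolated), via alkenylcopper 5 (not isolated)
Conditions: Mg, THF, 40 °C; CuBr·SMe2 (1.0 equiv), THF, −40 °C; then 2, −78 °C; NH4Cl (aq), −78 °C
Reagents that add atoms: none
Why: Syn-carbocupration of the acetylenic ester by the Grignard-derived alkylcopper at −78 °C, followed by protonation of the alkenylcopper with retention, should fix the E trisubstituted alkene (organocopper conjugate addition to an ynoate).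

Step 2
Reactants: 6 ethyl (E)-3-methyl-7-(trimethylsilyl)hept-2-en-6-ynoate
Product: 7 (E)-3-methyl-7-(trimethylsilyl)hept-2-en-6-yn-1-ol
Conditions: i-Bu2AlH (2.2 equiv), CH2Cl2, −78 → 0 °C; potassium sodium tartrate (KNaC4H4O6, aq)
Reagents that add atoms: none
Why: 1,2-Reduction of the enoate with i-Bu2AlH should give the allylic alcohol without touching the alkene geometry or the silylalkyne (hydride reduction of an ester).

Step 3
Reactants: 7 (E)-3-methyl-7-(trimethylsilyl)hept-2-en-6-yn-1-ol
Product: 8 diethyl (E)-3-methyl-7-(trimethylsilyl)hept-2-en-6-yn-1-yl phosphate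
Conditions: ClP(O)(OEt)2, Et3N, DMAP (cat.), CH2Cl2, 0 °C
Reagents that add atoms: diethyl chlorophosphate, ClP(=O)(OCC)OCC
Why: O-Phosphorylation of the primary allylic alcohol should install the leaving group for the allylic substitution.

Step 4
Reactants: 9 2-bromo-5-methylphenol
Product: 10 1-bromo-2-(methoxymethoxy)-4-methylbenzene
Conditions: MOMCl, i-Pr2NEt, CH2Cl2, 0 °C → rt
Reagents that add atoms: chloromethyl methyl ether, COCCl
Why: O-Alkylation (Williamson type) masks the phenol as a MOM acetal that should survive the organolithium, aluminium and borane reagents and is removed later by acid.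

Step 5
Reactants: 10 1-bromo-2-(methoxymethoxy)-4-methylbenzene; 8 diethyl (E)-3-methyl-7-(trimethylsilyl)hept-2-en-6-yn-1-yl phosphate
Product: 13 (R)-{5-[2-(methoxymethoxy)-4-methylphenyl]-5-methylhept-6-en-1-yn-1-yl}trimethylsilane, via aryllithium 11 (not isolated), via arylaluminium 12 (not isolated)
Conditions: n-BuLi, THF, −78 °C; Et2AlCl, −78 → 0 °C; then 8, CuCl2·2H2O (2 mol%), chiral sulfonate-bearing imidazolinium salt premetalated with Ag2O (1.25 mol%), THF, −30 °C
Reagents that add atoms: none
Why: Bromine–lithium exchange and transmetalation give an aryl(diethyl)aluminium whose aryl group should be transferred under NHC–copper catalysis in SN2′ fashion to the γ-carbon of the E-phosphate (copper-catalysed enantioselective allylic substitution), creating the aryl/methyl quaternary centre with the configuration set by the catalyst enantiomer.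

Step 6
Reactants: 13 (R)-{5-[2-(methoxymethoxy)-4-methylphenyl]-5-methylhept-6-en-1-yn-1-yl}trimethylsilane
Product: 16 (3R)-3-[2-(methoxymethoxy)-4-methylphenyl]-3-methylhept-6-yn-1-ol, via alkylborane 14 (not isolated), via silylalkyne alcohol 15 (not isolated)
Conditions: 9-BBN (1.3 equiv), THF, 0 °C → rt; then NaOH (3 M), H2O2 (30%), MeOH, 0 °C → rt
Reagents that add atoms: hydrogen peroxide, OO
Why: 9-BBN should add anti-Markovnikov to the monosubstituted vinyl group much faster than to the silylalkyne (hydroboration–oxidation), and the basic methanol then cleaves the alkynyl C–Si bond; the quaternary centre is not touched.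

Step 7
Reactants: 16 (3R)-3-[2-(methoxymethoxy)-4-methylphenyl]-3-methylhept-6-yn-1-ol
Product: 17 (3R)-3-[2-(methoxymethoxy)-4-methylphenyl]-3-methylhept-6-ynoic acid
Conditions: TEMPO (20 mol%), PhI(OAc)2 (2.2 equiv), MeCN/H2O 1:1, rt
Reagents that add atoms: water, O
Why: Nitroxyl-catalysed oxidation with PhI(OAc)2 in aqueous acetonitrile should take the primary alcohol through the aldehyde hydrate to the acid while sparing the MOM ether and the terminal alkyne.

Step 8
Reactants: 17 (3R)-3-[2-(methoxymethoxy)-4-methylphenyl]-3-methylhept-6-ynoic acid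
Product: 19 (4R)-4-(but-3-yn-1-yl)-4,7-dimethyl-3,4-dihydro-2H-chromen-2-one, via phenol acid 18 (not isolated)
Conditions: HCl (3 M aq), MeOH/THF, 50 °C
Reagents that add atoms: none
Why: Acid-catalysed acetal cleavage removes the MOM group, and the freed phenol should lactonise at once onto the acid arm held close by the gem-disubstituted carbon (Thorpe–Ingold-assisted Fischer lactonisation).

Step 9
Reactants: 19 (4R)-4-(but-3-yn-1-yl)-4,7-dimethyl-3,4-dihydro-2H-chromen-2-one
Product: 21 (4S)-3-bromo-4-(but-3-yn-1-yl)-4,7-dimethyl-3,4-dihydro-2H-chromen-2-one (both C3 epimers), via silyl ketene acetal 20 (not isolated)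
Conditions: TMSOTf (1.3 equiv), Et3N (1.6 equiv), CH2Cl2, 0 °C; then NBS (1.05 equiv), THF, −78 °C
Reagents that add atoms: N-bromosuccinimide, BrN1C(=O)CCC1=O
Why: Soft enolisation to the silyl ketene acetal avoids deprotonating the terminal alkyne, and electrophilic α-bromination with NBS then installs the bromine; the new centre needs no control because it becomes a planar radical in step 10.

Step 10
Reactants: 21 (4S)-3-bromo-4-(but-3-yn-1-yl)-4,7-dimethyl-3,4-dihydro-2H-chromen-2-one (both C3 epimers)
Product: 22 (3aR,9bR)-3-[(E)-bromomethylidene]-7,9b-dimethyl-2,3,3a,9b-tetrahydrocyclopenta[c]chromen-4(1H)-one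
Conditions: CuBr (20 mol%), TPMA [tris(2-pyridylmethyl)amine] (22 mol%), 1,2-dichloroethane (0.3 M), degassed, 80 °C
Reagents that add atoms: none
Why: Monovalent copper (CuBr/TPMA) reversibly abstracts the α-bromine of 21 to give the planar, carbonyl-stabilised radical at lactone C3 and a divalent copper bromide complex; the radical adds to the internal alkyne carbon and the resulting σ-vinyl radical takes bromine back from the divalent copper complex (or from 21), so the bromine that activated the α-carbon ends on the exocyclic carbon and no reagent atom is added. The closest known reaction type is the copper-catalysed (Kharasch-type) atom-transfer radical cyclisation of α-halo esters and amides onto alkynes to give halomethylidene five-membered rings. The cyclopentane closes in the 5-exo-dig mode. The new stereocentre is controlled by the lactone ring: the three-atom tether from the adjacent quaternary carbon can reach only the radical lobe on its own face, so the rings should be cis-fused and the carbonyl carbon (the future methyl) is held cis to the aryl group, while both C3 epimers of 21 converge through the same radical. The step needs E geometry, which should be secured because the rapidly inverting vinyl radical accepts bromine from the bulky copper complex on the side flanked by the ring CH2 group and away from the ring-fusion carbon, the E isomer also being the less strained one.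

Step 11
Reactants: 22 (3aR,9bR)-3-[(E)-bromomethylidene]-7,9b-dimethyl-2,3,3a,9b-tetrahydrocyclopenta[c]chromen-4(1H)-one
Product: 23 (3aR,9bR)-3-[(E)-bromomethylidene]-7,9b-dimethyl-1,2,3,3a,4,9b-hexahydrocyclopenta[c]chromen-4-ol (lactol; anomer mixture)
Conditions: i-Bu2AlH (1.2 equiv), CH2Cl2, −78 °C; potassium sodium tartrate (KNaC4H4O6, aq)
Reagents that add atoms: none
Why: Partial reduction of the aryl lactone at −78 °C should stop at the aluminium hemiacetal and give the lactol (lactone-to-lactol reduction) without touching the vinyl bromide.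

Step 12
Reactants: 23 (3aR,9bR)-3-[(E)-bromomethylidene]-7,9b-dimethyl-1,2,3,3a,4,9b-hexahydrocyclopenta[c]chromen-4-ol (lactol; anomer mixture)
Product: 25 2-[(1R,2R,3E)-3-(bromomethylidene)-1,2-dimethylcyclopentyl]-5-methylphenol, via tosylhydrazone 24 (not isolated)
Conditions: TsNHNH2, EtOH, 50 °C; then catecholborane, CHCl3, 0 °C; then NaOAc·3H2O, 60 °C
Reagents that add atoms: none
Why: The lactol opens to its hydroxy aldehyde and condenses with tosylhydrazine; hydride delivery from catecholborane and acetate-induced loss of sulfinate and N2 (Caglioti-type tosylhydrazone reduction) should convert CH=N into CH3 under near-neutral conditions that keep the adjacent stereocentre and the vinyl bromide.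

Step 13
Reactants: 25 2-[(1R,2R,3E)-3-(bromomethylidene)-1,2-dimethylcyclopentyl]-5-methylphenol
Product: 26 4-bromo-2-[(1R,2R,3E)-3-(bromomethylidene)-1,2-dimethylcyclopentyl]-5-methylphenol
Conditions: NBS (1.0 equiv), MeCN, −20 → 0 °C
Reagents that add atoms: N-bromosuccinimide, BrN1C(=O)CCC1=O
Why: Electrophilic aromatic bromination should occur para to the hydroxyl group, the only unhindered activated position (the free ortho position lies between OH and CH3), as in the bromination of thymol, and the electron-poor vinyl bromide does not react.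

**Compound list**

1 | (4-bromobut-1-yn-1-yl)trimethylsilane | C[Si](C)(C)C#CCCBr | starting material
2 | ethyl but-2-ynoate | CC#CC(=O)OCC | starting material
3 | [4-(trimethylsilyl)but-3-yn-1-yl]magnesium bromide | C[Si](C)(C)C#CCC[Mg]Br | intermediate
4 | [4-(trimethylsilyl)but-3-yn-1-yl]copper (MgBr2 complex) | C[Si](C)(C)C#CCC[Cu] | intermediate
5 | ethyl (Z)-2-cuprio-3-methyl-7-(trimethylsilyl)hept-2-en-6-ynoate | CCOC(=O)/C([Cu])=C(\C)CCC#C[Si](C)(C)C | intermediate
6 | ethyl (E)-3-methyl-7-(trimethylsilyl)hept-2-en-6-ynoate | CCOC(=O)/C=C(\C)CCC#C[Si](C)(C)C | intermediate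
7 | (E)-3-methyl-7-(trimethylsilyl)hept-2-en-6-yn-1-ol | OC/C=C(\C)CCC#C[Si](C)(C)C | intermediate
8 | diethyl (E)-3-methyl-7-(trimethylsilyl)hept-2-en-6-yn-1-yl phosphate | CCOP(=O)(OCC)OC/C=C(\C)CCC#C[Si](C)(C)C | intermediate
9 | 2-bromo-5-methylphenol | Cc1ccc(Br)c(O)c1 | starting material
10 | 1-bromo-2-(methoxymethoxy)-4-methylbenzene | COCOc1cc(C)ccc1Br | intermediate
11 | [2-(methoxymethoxy)-4-methylphenyl]lithium | COCOc1cc(C)ccc1[Li] | intermediate
12 | diethyl[2-(methoxymethoxy)-4-methylphenyl]aluminium | COCOc1cc(C)ccc1[Al](CC)CC | intermediate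
13 | (R)-{5-[2-(methoxymethoxy)-4-methylphenyl]-5-methylhept-6-en-1-yn-1-yl}trimethylsilane | COCOc1cc(C)ccc1[C@](C=C)(C)CCC#C[Si](C)(C)C | intermediate
14 | B-alkyl-9-borabicyclo[3.3.1]nonane adduct of 13 (boron on the terminal carbon of the former vinyl group) | COCOc1cc(C)ccc1[C@](CCB2C3CCCC2CCC3)(C)CCC#C[Si](C)(C)C | intermediate
15 | (3R)-3-[2-(methoxymethoxy)-4-methylphenyl]-3-methyl-7-(trimethylsilyl)hept-6-yn-1-ol | COCOc1cc(C)ccc1[C@](CCO)(C)CCC#C[Si](C)(C)C | intermediate
16 | (3R)-3-[2-(methoxymethoxy)-4-methylphenyl]-3-methylhept-6-yn-1-ol | COCOc1cc(C)ccc1[C@](CCO)(C)CCC#C | intermediate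
17 | (3R)-3-[2-(methoxymethoxy)-4-methylphenyl]-3-methylhept-6-ynoic acid | COCOc1cc(C)ccc1[C@](CC(=O)O)(C)CCC#C | intermediate
18 | (3R)-3-(2-hydroxy-4-methylphenyl)-3-methylhept-6-ynoic acid | Oc1cc(C)ccc1[C@](CC(=O)O)(C)CCC#C | intermediate
19 | (4R)-4-(but-3-yn-1-yl)-4,7-dimethyl-3,4-dihydro-2H-chromen-2-one | O=C1C[C@@](C)(CCC#C)c2ccc(C)cc2O1 | intermediate
20 | {[(4R)-4-(but-3-yn-1-yl)-4,7-dimethyl-4H-chromen-2-yl]oxy}trimethylsilane | C[Si](C)(C)OC1=C[C@@](C)(CCC#C)c2ccc(C)cc2O1 | intermediate
21 | (4S)-3-bromo-4-(but-3-yn-1-yl)-4,7-dimethyl-3,4-dihydro-2H-chromen-2-one (both C3 epimers) | O=C1C(Br)[C@@](C)(CCC#C)c2ccc(C)cc2O1 | intermediate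
22 | (3aR,9bR)-3-[(E)-bromomethylidene]-7,9b-dimethyl-2,3,3a,9b-tetrahydrocyclopenta[c]chromen-4(1H)-one | O=C1Oc2cc(C)ccc2[C@]3(C)CC/C(=C\Br)[C@@H]31 | intermediate
23 | (3aR,9bR)-3-[(E)-bromomethylidene]-7,9b-dimethyl-1,2,3,3a,4,9b-hexahydrocyclopenta[c]chromen-4-ol (anomer mixture) | OC1Oc2cc(C)ccc2[C@]3(C)CC/C(=C\Br)[C@@H]31 | intermediate
24 | N'-{[(1R,2R,5E)-5-(bromomethylidene)-2-(2-hydroxy-4-methylphenyl)-2-methylcyclopentyl]methylidene}-4-methylbenzenesulfonohydrazide | Oc1cc(C)ccc1[C@]2(C)CC/C(=C\Br)[C@@H]2C=NNS(=O)(=O)c1ccc(C)cc1 | intermediate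
25 | 2-[(1R,2R,3E)-3-(bromomethylidene)-1,2-dimethylcyclopentyl]-5-methylphenol | Oc1cc(C)ccc1[C@]2(C)CC/C(=C\Br)[C@@H]2C | intermediate
26 | 4-bromo-2-[(1R,2R,3E)-3-(bromomethylidene)-1,2-dimethylcyclopentyl]-5-methylphenol | Cc1cc(O)c([C@]2(C)CC/C(=C\Br)[C@@H]2C)cc1Br | target

**Step count**

Total: 13 steps. Longest linear sequence: 12 steps (steps 1 to 3, then 5 to 13).

**Steps most likely to fail, with fallbacks**

Step 10. Bromine transfer to the vinyl radical may be slow or unselective, which would erode the E/Z ratio, or the vinyl radical may shift a hydrogen atom from the angular methyl group before it is brominated. The fallback sets out from 13 and comes back at 26. Zirconocene-mediated reductive enyne cyclisation (Cp2ZrCl2, 2 n-BuLi, THF, −78 °C → rt) forms the same ring bond by syn-carbometalation and gives the zirconabicycle F1. Protonolysis (3 M HCl) gives the (E)-vinylsilane F2, in which hydrogen sits cis and silicon trans to the new bond by mechanism; here the ring is not templated, so the epimers at the methyl-bearing CH would have to be separated. NBS (2.2 equiv, MeCN, 0 °C) should replace silicon by bromine with retention and brominate the arene para to oxygen, giving the MOM ether F3, and HCl in MeOH then frees 26.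

Step 5. Chelation of the MOM oxygen to aluminium, or the ortho substituent itself, may slow aryl transfer and lower the SN2′ regioselectivity and the facial selectivity. The fallback sets out from 10 and 3 and comes back at 13; the roles of the partners are reversed. Heck coupling of 10 with ethyl crotonate (Pd(OAc)2, P(o-tol)3, Et3N, DMF, 100 °C) gives the aryl enoate F4, i-Bu2AlH reduction gives the allylic alcohol F5 and phosphorylation gives the phosphate F6. Copper-catalysed allylic substitution of F6 with the dialkylzinc F7 (from 3 and ZnCl2), using (CuOTf)2·C6H6 and a chiral pyridinyl peptide ligand, then delivers the alkyl chain to the aryl-bearing carbon and gives 13.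

Step 12. The hindered lactol may open too slowly for hydrazone formation, or the aldehyde may epimerise by enolisation at the adjacent ring carbon before it is reduced. The fallback sets out from 22 and comes back at 25. Exhaustive hydrosilane reduction of the lactone carbonyl (excess Et3SiH, B(C6F5)3 cat., CH2Cl2, rt) converts C(=O)–OAr directly into CH3 and gives the aryl triethylsilyl ether F8; TBAF (THF, 0 °C) then frees the phenol 25.

**Further compounds**

F1 | step 10 | bis(cyclopentadienyl)zirconabicycle from 13 (Zr bonded to the silyl-bearing vinyl carbon and to the CH2 group on the new ring CH) | COCOc1cc(C)ccc1[C@]2(C)CCC3=C([Si](C)(C)C)[Zr](C4C=CC=C4)(C4C=CC=C4)C[C@H]23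
F2 | step 10 | 2-{(1R,2R,3E)-1,2-dimethyl-3-[(trimethylsilyl)methylidene]cyclopentyl}-1-(methoxymethoxy)-5-methylbenzene | COCOc1cc(C)ccc1[C@]2(C)CC/C(=C\[Si](C)(C)C)[C@@H]2C
F3 | step 10 | 1-bromo-5-[(1R,2R,3E)-3-(bromomethylidene)-1,2-dimethylcyclopentyl]-4-(methoxymethoxy)-2-methylbenzene | COCOc1cc(C)c(Br)cc1[C@]2(C)CC/C(=C\Br)[C@@H]2C
F4 | step 5 | ethyl (E)-3-[2-(methoxymethoxy)-4-methylphenyl]but-2-enoate | CCOC(=O)/C=C(\C)c1ccc(C)cc1OCOC
F5 | step 5 | (E)-3-[2-(methoxymethoxy)-4-methylphenyl]but-2-en-1-ol | OC/C=C(\C)c1ccc(C)cc1OCOC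
F6 | step 5 | diethyl (E)-3-[2-(methoxymethoxy)-4-methylphenyl]but-2-en-1-yl phosphate | CCOP(=O)(OCC)OC/C=C(\C)c1ccc(C)cc1OCOC
F7 | step 5 | bis[4-(trimethylsilyl)but-3-yn-1-yl]zinc | C[Si](C)(C)C#CCC[Zn]CCC#C[Si](C)(C)C
F8 | step 12 | {2-[(1R,2R,3E)-3-(bromomethylidene)-1,2-dimethylcyclopentyl]-5-methylphenoxy}triethylsilane | CC[Si](CC)(CC)Oc1cc(C)ccc1[C@]2(C)CC/C(=C\Br)[C@@H]2C
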